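The runs are calculated with made-up constants.

The thing to watch is how much substrate is left at the end, not just how fast target appears. You asked for a quick number and your hunch was that hotter means more target, so here is how far that goes.

the same everywhere: free catalyst 1.3 mM

| flask | substrate | coupling partner | temperature | remark | time |
|---|---|---|---|---|---|
| Tuesday's | 0.67 M | 1 M | 35 °C | run made earlier |  |
| Thursday's | 1.5 M | 1 M | 68 °C | run made earlier |  |
| violet | 1.0 M | 1.00 M | 50 °C |  | 3.0 h |
| blue | 1.0 M | 1.00 M | 20 °C |  | 3.0 h |
| ochre | 1.0 M | 1.00 M | 80 °C |  | 3.0 h |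

Tuesday's run (percent of the substrate charged)

| time / h | target / % |
|---|---|
| 0.500 | 2.6 |
| 1.00 | 4.8 |
| 2.00 | 8.9 |
| 3.00 | 15.5 |
| 4.00 | 19.1 |

Thursday's run (percent of the substrate charged)

| time / min | target / % |
|---|---|
| 6.00 | 6.7 |
| 12.0 | 8.2 |
| 20.0 | 15.7 |
| 25.0 | 17.8 |
| 30.0 | 22.8 |
| 40.0 | 28.5 |
| 50.0 | 35.0 |

(scatter of a reading: 1 percentage point)

* the best flask by amount of target, in percent of the substrate charged; "all alike" if 1.5 percentage points covers them all (violet / blue / ochre / all alike)
* amount of target at the end, in percent of the substrate charged, violet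
* amount of target at the end, in percent of the substrate charged, blue
* amount of target at the end, in percent of the substrate charged, ochre



Both runs climb nearly straight, so I read each as a steady rate (zero order in substrate, as a reading only), taking the last reading over its time:

Tuesday's run: 0.0320 M h⁻¹
Thursday's run: 0.630 M h⁻¹

Between their temperatures, that gives an apparent activation energy of 78.9 kJ mol⁻¹. With it I turn each flask into one time, the emptying time: the substrate charged divided by the steady rate of target at that flask's temperature.

violet: 7.48 h
blue: 151 h
ochre: 0.617 h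

The emptying times of violet and blue are longer than their 3.0 h, so my target is that time over the emptying time: 40.1% for violet and 1.99% for blue. Ochre empties sooner than its 3.0 h is up, so I put it first and expect its substrate gone. That clock says when the substrate goes, not where it goes, so weigh ochre's target at the end.

The forecast gives ochre as best, with violet 39%, blue 3.3% and ochre 93%. Its blue is higher than mine. On the order it says: “Even so, ochre should remain the best flask.”

The flasks give ochre as best, with violet 41.2%, blue 1.93% and ochre 75.7%, so the forecast's ochre stands 17 percentage points too high.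

    coupling partner + free catalyst → catalyst intermediate A (k = 1.37 M⁻¹ s⁻¹, Ea = 52.0 kJ mol⁻¹)
    substrate + catalyst intermediate A → catalyst intermediate B (k = 97.4 M⁻¹ s⁻¹, Ea = 36.0 kJ mol⁻¹)
    catalyst intermediate B → catalyst intermediate C (k = 1.73 s⁻¹, Ea = 81.0 kJ mol⁻¹)
    catalyst intermediate C ⇌ by-product + catalyst intermediate D (K = 1.60 M, k = 1.87 s⁻¹, Ea = 77.0 kJ mol⁻¹, ΔH = 14.0 kJ mol⁻¹)
    catalyst intermediate D → free catalyst + target (k = 1.33 s⁻¹, Ea = 90.0 kJ mol⁻¹)
    2 substrate → self-condensation product (k = 2.69 × 10⁻⁴ M⁻¹ s⁻¹, Ea = 83.0 kJ mol⁻¹)
    2 catalyst intermediate A ⇌ resting dimer, settled at all times (K = 4900 M⁻¹, ΔH = 16.0 kJ mol⁻¹)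
    (constants at 80 °C)

Ochre, with its emptying time of 0.617 h, ends with substrate at 0%, and self-condensation product holds 24.3% of the substrate charged. Now repeat violet at 65 °C. The same reckoning gives an emptying time of 2.03 h, shorter than the 3.0 h allowed, so its substrate should be gone too. That flask ends with 0% of its substrate left, target at 77.4% and self-condensation product at 22.6%, with 23% of its coupling partner remaining.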